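The route rests on cutting two bonds at once, C3–C1′ and C4–C4a. Ring C then opens to an acyclic (R)-1-aryloxy-3-arylpropan-2-yl mesylate in which ring B still sits on C4. On ionisation ring B, whose C1′ is ortho to the pyran oxygen (on C2′) and para to the C4′ oxygen, bridges to C3 as a phenonium ion with inversion. C4a of the phloroglucinol-type ring A then opens the three-membered ring at C4. One operation thus moves ring B to C3, closes ring C and relays the glycidol stereocentre. A C8 ester blocks the second ortho site of ring A.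

Key step: step 9

Remark on the chemistry: C3 of the target is (R) (C2 > C1′ > C4 > H). Isoflavan numbering (O1, C2–C4, C4a–C8a, primes for ring B, ring D = dimethylpyran) is used throughout, also for open-chain precursors. TBS = tert-butyldimethylsilyl.

Step 1
Reactants: 1 methyl 2,4,6-trihydroxybenzoate
Product: 2 methyl 2,6-dihydroxy-4-methoxybenzoate
Conditions: Me2SO4 (1.0 equiv), K2CO3 (1.0 equiv), acetone, rt
Reagents that add atoms: dimethyl sulfate, COS(=O)(=O)OC
Why: Williamson O-methylation should take the 4-OH, the only hydroxyl not hydrogen-bonded to the ester carbonyl and therefore the most acidic and nucleophilic one.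

Step 2
Reactants: 2 methyl 2,6-dihydroxy-4-methoxybenzoate
Product: 3 methyl 2-(TBSO)-6-hydroxy-4-methoxybenzoate
Conditions: TBSCl (1.0 equiv), imidazole, DMF, 0 °C to rt
Reagents that add atoms: tert-butyldimethylsilyl chloride, CC(C)(C)[Si](C)(C)Cl
Why: Imidazole-mediated O-silylation of one of two equivalent phenols should stop at the mono stage, because the remaining OH then holds the ester carbonyl alone in a stronger hydrogen bond.

Step 3
Reactants: 3 methyl 2-(TBSO)-6-hydroxy-4-methoxybenzoate; 4 (S)-glycidol
Product: 5 methyl 2-(TBSO)-4-methoxy-6-{[(2R)-oxiran-2-yl]methoxy}benzoate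
Conditions: PPh3, DIAD, THF, 0 °C to rt
Reagents that add atoms: none
Why: Mitsunobu etherification takes place at the primary carbinol carbon of glycidol, so the stereocentre is untouched (the descriptor changes from S to R only through the CIP ranking).

Step 4
Reactants: 6 4-bromoresorcinol
Product: 7 2-bromo-5-(TBSO)phenol
Conditions: TBSCl (1.0 equiv), imidazole, CH2Cl2–DMF, −20 °C
Reagents that add atoms: tert-butyldimethylsilyl chloride, CC(C)(C)[Si](C)(C)Cl
Why: Sterically controlled O-silylation should favour the hydroxyl para to bromine, since the other one is flanked by bromine and held in an OH···Br contact.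

Step 5
Reactants: 7 2-bromo-5-(TBSO)phenol; 8 3-chloro-3-methylbut-1-yne
Product: 9 [4-bromo-3-(2-methylbut-3-yn-2-yloxy)phenoxy](tert-butyl)dimethylsilane
Conditions: DBU, CuCl2·2H2O (1 mol %), MeCN, 0 °C
Reagents that add atoms: none
Why: Copper-catalysed propargylic etherification of phenols with tertiary propargyl chlorides is the standard entry to 1,1-dimethylpropargyl aryl ethers and tolerates ortho halogen.

Step 6
Reactants: 9 [4-bromo-3-(2-methylbut-3-yn-2-yloxy)phenoxy](tert-butyl)dimethylsilane
Product: 12 [(8-bromo-2,2-dimethyl-2H-chromen-5-yl)oxy](tert-butyl)dimethylsilane, via allenylphenol 10 (not isolated), via o-quinone methide 11 (not isolated)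
Conditions: PhNEt2, 180 °C
Reagents that add atoms: none
Why: Aromatic propargyl Claisen rearrangement at the only free ortho carbon (bromine blocks the other), enolisation to 10, 1,5-hydrogen shift to 11 and oxa-6π electrocyclisation should close ring D on the oxygen next to the future C1′, which fixes the angular pyran regiochemistry.

Step 7
Reactants: 12 [(8-bromo-2,2-dimethyl-2H-chromen-5-yl)oxy](tert-butyl)dimethylsilane; 5 methyl 2-(TBSO)-4-methoxy-6-{[(2R)-oxiran-2-yl]methoxy}benzoate
Product: 15 methyl 2-(TBSO)-6-{(2R)-3-[5-(TBSO)-2,2-dimethyl-2H-chromen-8-yl]-2-hydroxypropoxy}-4-methoxybenzoate, via aryllithium 13 (not isolated), via arylmagnesium bromide 14 (not isolated)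
Conditions: 12 (1.3 equiv), n-BuLi, THF, −78 °C; MgBr2·OEt2, −78 to 0 °C; CuI (10 mol %), then 5, −30 to 0 °C; aqueous work-up
Reagents that add atoms: none
Why: Bromine–lithium exchange, transmetalation and copper-catalysed SN2 opening of the terminal epoxide at its CH2 carbon join the two halves without touching the stereocentre, and the ester, flanked by two ortho oxygens, should be too hindered to react at this temperature.

Step 8
Reactants: 15 methyl 2-(TBSO)-6-{(2R)-3-[5-(TBSO)-2,2-dimethyl-2H-chromen-8-yl]-2-hydroxypropoxy}-4-methoxybenzoate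
Product: 16 methyl 2-(TBSO)-6-{(2R)-3-[5-(TBSO)-2,2-dimethyl-2H-chromen-8-yl]-2-(methylsulfonyloxy)propoxy}-4-methoxybenzoate
Conditions: Ms2O, pyridine, CH2Cl2, 0 °C
Reagents that add atoms: methanesulfonic anhydride, CS(=O)(=O)OS(C)(=O)=O
Why: Plain O-sulfonylation keeps the C–O bond and hence the (R) configuration, and the chloride-free anhydride avoids a nucleophile that could intercept the activated β-aryl system.

Step 9
Reactants: 16 methyl 2-(TBSO)-6-{(2R)-3-[5-(TBSO)-2,2-dimethyl-2H-chromen-8-yl]-2-(methylsulfonyloxy)propoxy}-4-methoxybenzoate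
Product: 18 methyl (3R)-7-(TBSO)-3-[5-(TBSO)-2,2-dimethyl-2H-chromen-8-yl]-5-methoxychroman-8-carboxylate, via phenonium mesylate 17 (not isolated)
Conditions: HFIP (0.01 M), 2,6-di-tert-butylpyridine (1.5 equiv), rt to 45 °C
Reagents that add atoms: none
Why: Proposed new method: in strongly ionising, weakly nucleophilic HFIP the C3–OMs bond should ionise with rear-side help from C1′ of ring B (Ar1-3 participation, made fast by the pyran oxygen ortho and the silyloxy group para to C1′), which forms the C3–C1′ bond with inversion and gives the spiro-cyclopropane phenonium ion 17; C4a of ring A then attacks the CH2 corner (C4) in an SN2-like Friedel–Crafts step, the old C4–C1′ bond breaks, ring B rearomatises and the hindered base takes the proton. The closest known reaction types are the solvolytic 1,2-aryl shift of β-arylalkyl sulfonates, the Friedel–Crafts capture of phenonium ions by electron-rich arenes in HFIP and the 6-endo epoxide–arene cyclisation of aryl glycidyl ethers to chroman-3-ols; new is only their merger into one ring-forming aryl transposition. Ring C closes 6-endo with respect to the three-membered ring, and this mode should beat 5-exo attack at C3 because C3 is secondary and inductively deactivated by the neighbouring CH2OAr group and because an arene on a three-atom tether cannot reach the rear of C3. C3 is the only stereocentre and its configuration is relayed, not created, since the anti aryl participation inverts the (R)-carbinol carbon once and the capture at C4 does not touch it, which maps (R)-16 onto (3R)-18. Site selectivity on ring A is secured by the C8 ester, which occupies the second ortho position and turns the OCH2 arm towards C4a, while the meta carbon C6 is out of reach. Aryl participation must outrun hydride shift from C4, attack by the pyran oxygen and loss of MsOH by elimination, which the ortho/para donor pattern of ring B and the absence of any strong base or nucleophile should ensure, and the buffered medium spares the acid-sensitive chromene double bond and both silyl ethers.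

Step 10
Reactants: 18 methyl (3R)-7-(TBSO)-3-[5-(TBSO)-2,2-dimethyl-2H-chromen-8-yl]-5-methoxychroman-8-carboxylate
Product: 20 (3R)-3-(5-hydroxy-2,2-dimethyl-2H-chromen-8-yl)-5-methoxychroman-7-ol, via carboxylic acid 19 (not isolated)
Conditions: NaOH (2 M aq), MeOH, reflux, Ar; then 1 M HCl to pH 6, 40 °C
Reagents that add atoms: none
Why: Hydroxide cleaves both aryl silyl ethers and saponifies the ester, and the resulting 2,4,6-trioxygenated benzoic acid 19 should lose CO2 by ipso protonation on mild acidification, the hydrolysis–decarboxylation sequence that is standard for ester-blocked resorcinols, while C3 carries no acidic hydrogen and is not at risk.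

Compound list
1 | methyl 2,4,6-trihydroxybenzoate | COC(=O)c1c(O)cc(O)cc1O | starting material
2 | methyl 2,6-dihydroxy-4-methoxybenzoate | COC(=O)c1c(O)cc(OC)cc1O | intermediate
3 | methyl 2-(TBSO)-6-hydroxy-4-methoxybenzoate | COC(=O)c1c(O)cc(OC)cc1O[Si](C)(C)C(C)(C)C | intermediate
4 | (S)-glycidol | OC[C@H]1CO1 | starting material
5 | methyl 2-(TBSO)-4-methoxy-6-{[(2R)-oxiran-2-yl]methoxy}benzoate | COC(=O)c1c(O[Si](C)(C)C(C)(C)C)cc(OC)cc1OC[C@H]1CO1 | intermediate
6 | 4-bromoresorcinol | Oc1ccc(Br)c(O)c1 | starting material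
7 | 2-bromo-5-(TBSO)phenol | Oc1cc(O[Si](C)(C)C(C)(C)C)ccc1Br | intermediate
8 | 3-chloro-3-methylbut-1-yne | CC(C)(Cl)C#C | starting material
9 | [4-bromo-3-(2-methylbut-3-yn-2-yloxy)phenoxy](tert-butyl)dimethylsilane | C#CC(C)(C)Oc1cc(O[Si](C)(C)C(C)(C)C)ccc1Br | intermediate
10 | 6-bromo-3-(TBSO)-2-(3-methylbuta-1,2-dien-1-yl)phenol (allenylphenol, not isolated) | Oc1c(Br)ccc(O[Si](C)(C)C(C)(C)C)c1C=C=C(C)C | intermediate
11 | 2-bromo-5-(TBSO)-6-(3-methylbut-2-en-1-ylidene)cyclohexa-2,4-dien-1-one (o-quinone methide, not isolated) | O=C1C(Br)=CC=C(O[Si](C)(C)C(C)(C)C)/C1=C/C=C(C)C | intermediate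
12 | [(8-bromo-2,2-dimethyl-2H-chromen-5-yl)oxy](tert-butyl)dimethylsilane | CC1(C)C=Cc2c(O[Si](C)(C)C(C)(C)C)ccc(Br)c2O1 | intermediate
13 | [5-(TBSO)-2,2-dimethyl-2H-chromen-8-yl]lithium (not isolated) | CC1(C)C=Cc2c(O[Si](C)(C)C(C)(C)C)ccc([Li])c2O1 | intermediate
14 | [5-(TBSO)-2,2-dimethyl-2H-chromen-8-yl]magnesium bromide (not isolated) | CC1(C)C=Cc2c(O[Si](C)(C)C(C)(C)C)ccc([Mg]Br)c2O1 | intermediate
15 | methyl 2-(TBSO)-6-{(2R)-3-[5-(TBSO)-2,2-dimethyl-2H-chromen-8-yl]-2-hydroxypropoxy}-4-methoxybenzoate | COC(=O)c1c(O[Si](C)(C)C(C)(C)C)cc(OC)cc1OC[C@H](O)Cc1ccc(O[Si](C)(C)C(C)(C)C)c2C=CC(C)(C)Oc12 | intermediate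
16 | (2R)-mesylate of 15 | COC(=O)c1c(O[Si](C)(C)C(C)(C)C)cc(OC)cc1OC[C@H](OS(C)(=O)=O)Cc1ccc(O[Si](C)(C)C(C)(C)C)c2C=CC(C)(C)Oc12 | intermediate
17 | phenonium mesylate: spiro-cyclopropane of C3, C4 and C1′, drawn as the C4′ silyloxocarbenium form; the spiro centre is left open because both rotamer-derived forms converge (not isolated) | COC(=O)c1c(O[Si](C)(C)C(C)(C)C)cc(OC)cc1OC[C@@H]1CC12C=CC(=[O+][Si](C)(C)C(C)(C)C)C3=C2OC(C)(C)C=C3.CS(=O)(=O)[O-] | intermediate
18 | methyl (3R)-7-(TBSO)-3-[5-(TBSO)-2,2-dimethyl-2H-chromen-8-yl]-5-methoxychroman-8-carboxylate | COc1cc(O[Si](C)(C)C(C)(C)C)c(C(=O)OC)c2c1C[C@H](c1ccc(O[Si](C)(C)C(C)(C)C)c3c1OC(C)(C)C=C3)CO2 | intermediate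
19 | (3R)-7-hydroxy-3-(5-hydroxy-2,2-dimethyl-2H-chromen-8-yl)-5-methoxychroman-8-carboxylic acid (not isolated) | COc1cc(O)c(C(=O)O)c2c1C[C@H](c1ccc(O)c3c1OC(C)(C)C=C3)CO2 | intermediate
20 | (3R)-3-(5-hydroxy-2,2-dimethyl-2H-chromen-8-yl)-5-methoxychroman-7-ol | COc1cc(O)cc2c1C[C@H](c1ccc(O)c3c1OC(C)(C)C=C3)CO2 | target

Total step count: 10. Longest linear sequence: 7 steps (steps 4–10). The ring A branch, steps 1–3 and 7–10, is equally long.

Steps most likely to fail

1. Step 9 (Proposed new method).
- What may go wrong: capture of the phenonium ion at C3 or by the ester carbonyl oxygen instead of at C4; hydride shift from C4 to a ring-B benzylic cation followed by elimination; participation of the pyran oxygen with loss of ring D.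
- Fallback (known chemistry): ring C is built first and ring B is brought in afterwards by a stereoinvertive substitution. It sets out from epoxide 5. A 6-endo epoxide–arene cyclisation (HFIP, 50 °C, or catalytic AuCl3/AgOTf) at the only free ortho carbon should give methyl (3R)-7-(TBSO)-3-hydroxy-5-methoxychroman-8-carboxylate F1. TsCl, pyridine and DMAP convert it into methyl (3R)-7-(TBSO)-5-methoxy-3-(tosyloxy)chroman-8-carboxylate F2. Copper-catalysed SN2-type cross-coupling of this secondary tosylate with arylmagnesium bromide 14 (CuI, TMEDA, LiOMe, THF, 0 °C) runs with inversion and comes back to the route at 18.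

2. Step 7.
- What may go wrong: magnesium(II)-induced opening of the epoxide by bromide; premature epoxide–arene cyclisation of the electron-rich glycidyl ether; slow transfer of the ortho-substituted aryl group.
- Fallback: the order in which the three-carbon unit is joined is reversed, so that the ester-bearing partner meets no organometallic reagent. It sets out from 14 (made from 12 as in step 7) and phenol 3. 14 opens (R)-epichlorohydrin at the epoxide CH2 (CuI cat., THF, −30 °C) to (2R)-1-chloro-3-[5-(TBSO)-2,2-dimethyl-2H-chromen-8-yl]propan-2-ol F3. Aqueous NaOH in Et2O closes it to tert-butyl(dimethyl)[(2,2-dimethyl-8-{[(2R)-oxiran-2-yl]methyl}-2H-chromen-5-yl)oxy]silane F4. Phenol 3 then opens F4 at the terminal carbon under (salen)Co(III) catalysis at rt, which forms O1–C2 in place of C4–C1′ and comes back to the route at 15.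

3. Step 10.
- What may go wrong: sluggish saponification of the doubly ortho-substituted ester; air oxidation of the phenolates; thermal ring opening of the pyran and reclosure onto the C4′ oxygen once that oxygen is free.
- Fallback: the blocking carbon is removed reductively while both silyl ethers stay in place. It sets out from 18. DIBAL-H (CH2Cl2, −78 to 0 °C) should give {(3R)-7-(TBSO)-3-[5-(TBSO)-2,2-dimethyl-2H-chromen-8-yl]-5-methoxychroman-8-yl}methanol F5. MnO2 oxidises it to the corresponding chroman-8-carbaldehyde F6. Rhodium-catalysed Tsuji–Wilkinson decarbonylation ([Rh(cod)Cl]2, dppp, xylene, reflux) gives the 7,4′-bis-TBS ether of the target F7. TBAF (THF, 0 °C) then comes back to the route at 20.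

Further compounds
F1 | step 9 | methyl (3R)-7-(TBSO)-3-hydroxy-5-methoxychroman-8-carboxylate | COc1cc(O[Si](C)(C)C(C)(C)C)c(C(=O)OC)c2c1C[C@@H](O)CO2
F2 | step 9 | methyl (3R)-7-(TBSO)-5-methoxy-3-(tosyloxy)chroman-8-carboxylate | COc1cc(O[Si](C)(C)C(C)(C)C)c(C(=O)OC)c2c1C[C@@H](OS(=O)(=O)c1ccc(C)cc1)CO2
F3 | step 7 | (2R)-1-chloro-3-[5-(TBSO)-2,2-dimethyl-2H-chromen-8-yl]propan-2-ol | ClC[C@H](O)Cc1ccc(O[Si](C)(C)C(C)(C)C)c2C=CC(C)(C)Oc12
F4 | step 7 | tert-butyl(dimethyl)[(2,2-dimethyl-8-{[(2R)-oxiran-2-yl]methyl}-2H-chromen-5-yl)oxy]silane | CC1(C)C=Cc2c(O[Si](C)(C)C(C)(C)C)ccc(C[C@@H]3CO3)c2O1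
F5 | step 10 | {(3R)-7-(TBSO)-3-[5-(TBSO)-2,2-dimethyl-2H-chromen-8-yl]-5-methoxychroman-8-yl}methanol | COc1cc(O[Si](C)(C)C(C)(C)C)c(CO)c2c1C[C@H](c1ccc(O[Si](C)(C)C(C)(C)C)c3c1OC(C)(C)C=C3)CO2
F6 | step 10 | (3R)-7-(TBSO)-3-[5-(TBSO)-2,2-dimethyl-2H-chromen-8-yl]-5-methoxychroman-8-carbaldehyde | COc1cc(O[Si](C)(C)C(C)(C)C)c(C=O)c2c1C[C@H](c1ccc(O[Si](C)(C)C(C)(C)C)c3c1OC(C)(C)C=C3)CO2
F7 | step 10 | 7,4′-bis-TBS ether of the target | COc1cc(O[Si](C)(C)C(C)(C)C)cc2c1C[C@H](c1ccc(O[Si](C)(C)C(C)(C)C)c3c1OC(C)(C)C=C3)CO2
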